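The only alkene of the seven-membered ring, C5=C6 (guaiane numbering), is flanked by the stereocentres C1 and C7. This pattern is the retron of a divinylcyclopropane rearrangement, so the ring is cut at C7–C8 and C1–C10 into a cyclopentenyl diene (C1=C5–C6=C7) and a three-carbon carbenoid (C8–C10). In one operation a chiral dirhodium vinylcarbenoid cyclopropanates the Z C6=C7 bond and the adduct rearranges, closing the cycloheptadiene and setting C1, C7 and C10. The precursor is a cyclopentene that already carries quaternary C4 and the benzylic centre (both built on a dihydrocoumarin template) and a Z silyloxy diene arm; its arene is blocked by two bromines that later become the formyl groups.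

Key step: step 13

Numbering and abbreviation: guaiane locants are used throughout (cyclopentane C1–C5 with quaternary C4; seven-membered ring C1, C5–C10; C11 is the carbinol carbon, C1′ the benzylic carbon); Ar′ = 3,5-dibromo-2,4,6-trimethoxyphenyl.

Assumption: the (R,S) ligand of step 1 and the S catalyst of step 13 are named from the sense of induction known for unsubstituted coumarins and for styrene-type alkenes; if a first run shows the opposite sense, the mirror-image ligand or catalyst is used with nothing else changed.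

**Step 1**
Reactants: 1 5,7-dimethoxycoumarin; 2 isobutylmagnesium bromide
Product: 3 (4R)-5,7-dimethoxy-4-(2-methylpropyl)chroman-2-one
Conditions: CuBr·SMe2 (5 mol%), (R,S)-rev-Josiphos (6 mol%), t-BuOMe/CH2Cl2, −72 °C; then cold 1 M HCl
Reagents that add atoms: none
Why: Copper-catalysed asymmetric conjugate addition of a Grignard reagent to the coumarin enoate, in which the chiral ferrocenyl diphosphine–copper complex chooses the face of the beta carbon and so should set the benzylic centre C1′ as R, while the lactone keeps one phenol oxygen in a ring that steers the next two steps.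

**Step 2**
Reactants: 3 (4R)-4-isobutyl lactone
Product: 4 (3R,4R)-5,7-dimethoxy-3-methyl-4-(2-methylpropyl)chroman-2-one (3,4-trans)
Conditions: LiN(SiMe3)2, THF, −78 °C; MeI, −78 → −20 °C
Reagents that add atoms: iodomethane, CI
Why: Lactone enolate alkylation, expected trans to the pseudoaxial isobutyl group, although the configuration at C3 is of no consequence because this centre is enolized again in step 3.

**Step 3**
Reactants: 4 trans-3-methyl lactone
Product: 5 (3R,4S)-3-allyl-5,7-dimethoxy-3-methyl-4-(2-methylpropyl)chroman-2-one (allyl trans, methyl cis to isobutyl)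
Conditions: LiN(SiMe3)2, THF/DMPU, −78 °C; allyl bromide, −78 → 0 °C
Reagents that add atoms: allyl bromide, C=CCBr
Why: Second enolate alkylation, in which the isobutyl group is held pseudoaxial by the peri 5-methoxy group and shields one face of the tetrasubstituted enolate, so that the allyl group should enter trans to it and fix the quaternary centre (future C4, R) relative to C1′.

**Step 4**
Reactants: 5 allyl methyl lactone
Product: 6 (3R,4S)-3-allyl-5,7-dimethoxy-3-methyl-4-(2-methylpropyl)chroman-2-ol (lactol, both anomers)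
Conditions: i-Bu2AlH (1.1 equiv), CH2Cl2, −78 °C; aq. potassium sodium tartrate
Reagents that add atoms: none
Why: Partial reduction of a lactone to the lactol with a dialkylaluminium hydride, which stops at the hemiacetal stage because the hindered tetrahedral aluminate does not collapse at −78 °C.

**Step 5**
Reactants: 6 lactol
Product: 7 (2R,3S)-2-allyl-2,5-dimethyl-3-(2,4,6-trimethoxyphenyl)hexanal
Conditions: K2CO3, MeI, DMF, 23 °C
Reagents that add atoms: iodomethane, CI
Why: Williamson ether synthesis on the phenoxide of the ring-opened hydroxy aldehyde (ring–chain tautomer of the lactol), which traps the open form as the third aryl methyl ether and frees the aldehyde, whose alpha carbon is quaternary and therefore cannot epimerize.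

**Step 6**
Reactants: 7 pentenal
Product: 8 (2R)-2-methyl-2-[(1S)-3-methyl-1-(2,4,6-trimethoxyphenyl)butyl]cyclopentan-1-one
Conditions: [Rh(nbd)(dppe)]BF4 (5 mol%, activated with H2), CH2Cl2, 23 °C
Reagents that add atoms: none
Why: Rhodium-catalysed intramolecular alkene hydroacylation of a 2,2-disubstituted pent-4-enal (C–H oxidative addition, alkene insertion, reductive elimination), which joins the formyl carbon (C5) to the terminal alkene carbon (C1) and closes the cyclopentanone without touching either stereocentre.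

**Step 7**
Reactants: 8 cyclopentanone
Product: 9 (2R)-2-[(1S)-1-(3,5-dibromo-2,4,6-trimethoxyphenyl)-3-methylbutyl]-2-methylcyclopentan-1-one
Conditions: NBS (2.1 equiv), MeCN, 0 → 23 °C
Reagents that add atoms: N-bromosuccinimide, O=C1CCC(=O)N1Br
Why: Electrophilic aromatic bromination at the two free ring positions, each activated by two ortho and one para methoxy group, which gives a fully substituted arene that the carbenoid of step 13 cannot alkylate and that carries the handles for the later formylation.

**Step 8**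
Reactants: 9 dibromo ketone
Product: 10 (5R)-5-[(1R)-1-Ar′-3-methylbutyl]-5-methylcyclopent-1-en-1-yl trifluoromethanesulfonate
Conditions: KN(SiMe3)2, THF, −78 °C; PhNTf2, −78 → 0 °C
Reagents that add atoms: N-phenylbis(trifluoromethanesulfonimide), O=S(=O)(N(c1ccccc1)S(=O)(=O)C(F)(F)F)C(F)(F)F
Why: Enol triflate formation from the potassium enolate, which can form only toward C1 because C4 is quaternary, so that one alkenyl triflate regioisomer is expected.

**Step 9**
Reactants: 10 alkenyl triflate; 11 2-methylbut-3-yn-2-ol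
Product: 12 4-{(5R)-5-[(1R)-1-Ar′-3-methylbutyl]-5-methylcyclopent-1-en-1-yl}-2-methylbut-3-yn-2-ol
Conditions: Pd(PPh3)2Cl2 (5 mol%), CuI (10 mol%), Et3N, THF, 23 °C
Reagents that add atoms: none
Why: Sonogashira coupling of the alkenyl triflate with the terminal alkyne, selective because oxidative addition into the two hindered, electron-rich aryl bromides is far slower at room temperature.

**Step 10**
Reactants: 12 enyne alcohol
Product: 13 (3Z)-4-{(5R)-5-[(1R)-1-Ar′-3-methylbutyl]-5-methylcyclopent-1-en-1-yl}-2-methylbut-3-en-2-ol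
Conditions: H2 (1 atm), Pd/CaCO3 poisoned with Pb(OAc)2, quinoline, EtOAc, 23 °C
Reagents that add atoms: none
Why: Lindlar semihydrogenation, in which syn addition of hydrogen to the alkyne on the poisoned palladium surface gives the Z C6=C7 alkene and stops before the diene or the aryl bromides are reduced.

**Step 11**
Reactants: 13 Z-dienol
Product: 14 triethylsilyl ether of 13, (5R)-1-[(1Z)-3-methyl-3-(triethylsilyloxy)but-1-en-1-yl]-5-[(1R)-1-Ar′-3-methylbutyl]-5-methylcyclopent-1-ene
Conditions: Et3SiOTf, 2,6-lutidine, CH2Cl2, −78 → 0 °C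
Reagents that add atoms: triethylsilyl trifluoromethanesulfonate, CC[Si](CC)(CC)OS(=O)(=O)C(F)(F)F
Why: Silylation of the tertiary alcohol with a silyl triflate and a hindered base, which removes the O–H bond that a rhodium carbenoid would attack (insertion or ylide formation followed by [2,3] shift) while C11 remains without any hydrogen.

**Step 12**
Reactants: 15 methyl (E)-pent-3-enoate
Product: 16 methyl (E)-2-diazopent-3-enoate
Conditions: p-ABSA, DBU, MeCN, 0 °C; used at once
Reagents that add atoms: 4-acetamidobenzenesulfonyl azide, CC(=O)Nc1ccc(cc1)S(=O)(=O)N=[N+]=[N-]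
Why: Regitz diazo transfer to the alpha carbon of a beta,gamma-unsaturated ester, which keeps the E alkene and gives a vinyldiazoacetate that is used cold and fresh because it slowly closes to a pyrazole.

**Step 13**
Reactants: 14 Z-dienyl cyclopentene silyl ether; 16 methyl (E)-2-diazopent-3-enoate
Product: 18 methyl (1R,4R,7S,10R)-4-[(1R)-1-Ar′-3-methylbutyl]-11-(triethylsilyloxy)guaia-5,8-diene-8-carboxylate, via all-cis divinylcyclopropane 17 (not isolated)
Conditions: Rh2(S-DOSP)4 [dirhodium tetrakis((S)-N-(4-dodecylphenylsulfonyl)prolinate), 2 mol%], hexanes, −20 → 23 °C, slow addition of 16 (3 equiv); then toluene, 90 °C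
Reagents that add atoms: none
Why: The dirhodium catalyst converts 16 into a donor/acceptor vinylcarbenoid that adds to the Z C6=C7 bond in a concerted, asynchronous cyclopropanation (bonding first at C7, charge build-up at allylic C6) with the propenyl group cis to both alkene substituents, giving cyclopropane 17, which on heating undergoes the [3,3] shift through a boat transition state, breaking C6–C8 and forming C1–C10. The closest known reaction type is the tandem cyclopropanation–Cope rearrangement of rhodium vinylcarbenoids with 1,3-dienes, established for cis-substituted dienes but not for one with a tertiary alkyl group on the alkene. The seven-membered ring (C1, C5–C10) is closed by the sigmatropic C1–C10 bond formation of the cis-divinylcyclopropane, after the intermolecular step has made C7–C8. C7 is set by the alkene face that the chiral catalyst selects, while C1 and C10 follow from the boat geometry: the E substituents at both termini (C2 on C1, methyl on C10) point outward and end cis to each other and trans to the C7 substituent, and the new bond forms on the cyclopentene face syn to the C4 methyl and anti to the large side chain, as the target requires. The step needs site selectivity for C6=C7 over the ring alkene, the arene, the allylic C–H bonds and the ether oxygen, and face selectivity matched to C4; the first rests on the known preference of these carbenoids for cis-disubstituted alkenes, the fully substituted arene and the hindered silyl ether, the second on catalyst control reinforced by the side chain shielding one face of the twisted diene. Because C11 is quaternary, the cyclopropane has no hydrogen for a competing homodienyl 1,5-shift, so a slow Cope step can be forced thermally.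

**Step 14**
Reactants: 18 diene ester
Product: 19 methyl (1R,4R,7S,8RS,10R)-4-[(1R)-1-Ar′-3-methylbutyl]-11-(triethylsilyloxy)guai-5-ene-8-carboxylate (C8 epimers)
Conditions: Cu(OAc)2·H2O (5 mol%), 1,2-bis(diphenylphosphino)benzene (5 mol%), MeSiH(OEt)2, t-BuOH, toluene, 23 °C
Reagents that add atoms: none
Why: Copper hydride catalysed conjugate reduction of the enoate (Stryker-type), which delivers hydride to C9 only, leaves the isolated C5=C6 alkene and the aryl bromides alone, avoids basic conditions that could deprotonate C10, and creates a C8 centre whose configuration does not matter.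

**Step 15**
Reactants: 19 saturated ester
Product: 20 (1R,4R,7S,8RS,10R)-4-[(1R)-1-Ar′-3-methylbutyl]-11-(triethylsilyloxy)guai-5-ene-8-carboxylic acid
Conditions: LiOH, THF/MeOH/H2O, 60 °C; then 1 M HCl to pH 4, 0 °C
Reagents that add atoms: lithium hydroxide, [Li+].[OH-]
Why: Ester saponification by acyl–oxygen cleavage, carried out with the tertiary silyl ether still in place so that the acid cannot close a lactone onto the C11 oxygen.

**Step 16**
Reactants: 20 carboxylic acid
Product: 22 (1R,4R,7R,10R)-4-[(1R)-1-Ar′-3-methylbutyl]-11-(triethylsilyloxy)guai-5-ene, via Barton ester 21 (not isolated)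
Conditions: 2-mercaptopyridine N-oxide, DCC, DMAP (cat.), CH2Cl2, 23 °C, dark; then t-BuSH (20 equiv), hν (tungsten lamp), 23 °C
Reagents that add atoms: none
Why: Barton reductive decarboxylation, in which the thiohydroxamate ester fragments under visible light to the secondary C8 radical and a large excess of thiol transfers hydrogen faster than the radical can add to C5=C6, while thiyl radicals do not abstract the aryl bromines.

**Step 17**
Reactants: 22 dibromo silyl ether
Product: 23 2,4,6-trimethoxy-5-[(1R)-3-methyl-1-[(1R,4R,7R,10R)-11-(triethylsilyloxy)guai-5-en-4-yl]butyl]benzene-1,3-dicarbaldehyde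
Conditions: t-BuLi (4.4 equiv), THF, −78 °C; DMF, −78 → 0 °C; then H2O
Reagents that add atoms: N,N-dimethylformamide, CN(C)C=O
Why: Double bromine–lithium exchange followed by formylation of the aryllithium sites with a formamide (Bouveault aldehyde synthesis), each carbanion being flanked by two coordinating methoxy groups, which installs both aldehydes without the Lewis acids of a Friedel–Crafts formylation that would ionize the tertiary silyl ether.

**Step 18**
Reactants: 23 dialdehyde silyl ether
Product: 24 5-[(1R)-1-[(1R,4R,7R,10R)-11-hydroxyguai-5-en-4-yl]-3-methylbutyl]-2,4,6-trimethoxybenzene-1,3-dicarbaldehyde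
Conditions: HF·pyridine, pyridine/THF, 0 → 23 °C
Reagents that add atoms: none
Why: Fluoride-induced cleavage of the triethylsilyl ether under pyridine-buffered conditions, mild enough to leave the aldehydes, the trisubstituted alkene and the tertiary alcohol unchanged.

**Step 19**
Reactants: 24 trimethyl ether
Product: 25 (−)-macrocarpal D, 5-[(1R)-1-[(1R,4R,7R,10R)-11-hydroxyguai-5-en-4-yl]-3-methylbutyl]-2,4,6-trihydroxybenzene-1,3-dicarbaldehyde
Conditions: NaSEt (12 equiv), DMF, 120 °C; then cold dilute HCl to pH 3
Reagents that add atoms: none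
Why: Nucleophilic demethylation of the three aryl methyl ethers by thiolate (SN2 at methyl), favoured because every methoxy group is ortho or para to a formyl group, under basic conditions that spare the tertiary alcohol and the alkene.

**Compound list**

1 | 5,7-dimethoxycoumarin (5,7-dimethoxy-2H-chromen-2-one) | O=c1ccc2c(OC)cc(OC)cc2o1 | starting material
2 | isobutylmagnesium bromide | CC(C)C[Mg]Br | starting material
3 | (4R)-5,7-dimethoxy-4-(2-methylpropyl)chroman-2-one | CC(C)C[C@H]1c2c(OC)cc(OC)cc2OC(=O)C1 | intermediate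
4 | (3R,4R)-5,7-dimethoxy-3-methyl-4-(2-methylpropyl)chroman-2-one (3,4-trans) | CC(C)C[C@H]1c2c(OC)cc(OC)cc2OC(=O)[C@@H]1C | intermediate
5 | (3R,4S)-3-allyl-5,7-dimethoxy-3-methyl-4-(2-methylpropyl)chroman-2-one (allyl trans to isobutyl) | CC(C)C[C@H]1c2c(OC)cc(OC)cc2OC(=O)[C@]1(C)CC=C | intermediate
6 | (3R,4S)-3-allyl-5,7-dimethoxy-3-methyl-4-(2-methylpropyl)chroman-2-ol (lactol, anomer mixture) | CC(C)C[C@H]1c2c(OC)cc(OC)cc2OC(O)[C@]1(C)CC=C | intermediate
7 | (2R,3S)-2-allyl-2,5-dimethyl-3-(2,4,6-trimethoxyphenyl)hexanal | CC(C)C[C@@H](c1c(OC)cc(OC)cc1OC)[C@@](C)(CC=C)C=O | intermediate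
8 | (2R)-2-methyl-2-[(1S)-3-methyl-1-(2,4,6-trimethoxyphenyl)butyl]cyclopentan-1-one | CC(C)C[C@@H](c1c(OC)cc(OC)cc1OC)[C@@]1(C)CCCC1=O | intermediate
9 | (2R)-2-[(1S)-1-(3,5-dibromo-2,4,6-trimethoxyphenyl)-3-methylbutyl]-2-methylcyclopentan-1-one | CC(C)C[C@@H](c1c(OC)c(Br)c(OC)c(Br)c1OC)[C@@]1(C)CCCC1=O | intermediate
10 | (5R)-5-[(1R)-1-(3,5-dibromo-2,4,6-trimethoxyphenyl)-3-methylbutyl]-5-methylcyclopent-1-en-1-yl trifluoromethanesulfonate | CC(C)C[C@@H](c1c(OC)c(Br)c(OC)c(Br)c1OC)[C@@]1(C)CCC=C1OS(=O)(=O)C(F)(F)F | intermediate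
11 | 2-methylbut-3-yn-2-ol | CC(C)(O)C#C | starting material
12 | 4-{(5R)-5-[(1R)-1-(3,5-dibromo-2,4,6-trimethoxyphenyl)-3-methylbutyl]-5-methylcyclopent-1-en-1-yl}-2-methylbut-3-yn-2-ol | CC(C)C[C@@H](c1c(OC)c(Br)c(OC)c(Br)c1OC)[C@@]1(C)CCC=C1C#CC(C)(C)O | intermediate
13 | (3Z)-4-{(5R)-5-[(1R)-1-(3,5-dibromo-2,4,6-trimethoxyphenyl)-3-methylbutyl]-5-methylcyclopent-1-en-1-yl}-2-methylbut-3-en-2-ol | CC(C)C[C@@H](c1c(OC)c(Br)c(OC)c(Br)c1OC)[C@@]1(C)CCC=C1/C=C\C(C)(C)O | intermediate
14 | triethylsilyl ether of 13 (key-step precursor, Z-dienyl cyclopentene) | CC(C)C[C@@H](c1c(OC)c(Br)c(OC)c(Br)c1OC)[C@@]1(C)CCC=C1/C=C\C(C)(C)O[Si](CC)(CC)CC | intermediate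
15 | methyl (E)-pent-3-enoate | C/C=C/CC(=O)OC | starting material
16 | methyl (E)-2-diazopent-3-enoate | COC(=O)C(=[N+]=[N-])/C=C/C | intermediate
17 | methyl 2-(cyclopentenyl)-1-[(E)-prop-1-enyl]-3-[2-(triethylsilyloxy)propan-2-yl]cyclopropane-1-carboxylate with the cyclopentenyl, propenyl and silyloxypropyl groups all cis (C6, C7, C8 cyclopropane) | CC(C)C[C@@H](c1c(OC)c(Br)c(OC)c(Br)c1OC)[C@@]1(C)CCC=C1[C@@H]2[C@H](C(C)(C)O[Si](CC)(CC)CC)[C@]2(C(=O)OC)/C=C/C | intermediate
18 | methyl (1R,4R,7S,10R)-4-[(1R)-1-(3,5-dibromo-2,4,6-trimethoxyphenyl)-3-methylbutyl]-11-(triethylsilyloxy)guaia-5,8-diene-8-carboxylate (key-step product) | CC(C)C[C@@H](c1c(OC)c(Br)c(OC)c(Br)c1OC)[C@@]1(C)CC[C@H]2C1=C[C@H](C(C)(C)O[Si](CC)(CC)CC)C(C(=O)OC)=C[C@H]2C | intermediate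
19 | methyl (1R,4R,7S,8RS,10R)-4-[(1R)-1-(3,5-dibromo-2,4,6-trimethoxyphenyl)-3-methylbutyl]-11-(triethylsilyloxy)guai-5-ene-8-carboxylate | CC(C)C[C@@H](c1c(OC)c(Br)c(OC)c(Br)c1OC)[C@@]1(C)CC[C@H]2C1=C[C@H](C(C)(C)O[Si](CC)(CC)CC)C(C(=O)OC)C[C@H]2C | intermediate
20 | corresponding guai-5-ene-8-carboxylic acid (C8 epimers) | CC(C)C[C@@H](c1c(OC)c(Br)c(OC)c(Br)c1OC)[C@@]1(C)CC[C@H]2C1=C[C@H](C(C)(C)O[Si](CC)(CC)CC)C(C(=O)O)C[C@H]2C | intermediate
21 | 2-thioxopyridin-1(2H)-yl ester of 20 (Barton ester) | CC(C)C[C@@H](c1c(OC)c(Br)c(OC)c(Br)c1OC)[C@@]1(C)CC[C@H]2C1=C[C@H](C(C)(C)O[Si](CC)(CC)CC)C(C(=O)ON3C=CC=CC3=S)C[C@H]2C | intermediate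
22 | (1R,4R,7R,10R)-4-[(1R)-1-(3,5-dibromo-2,4,6-trimethoxyphenyl)-3-methylbutyl]-11-(triethylsilyloxy)guai-5-ene | CC(C)C[C@@H](c1c(OC)c(Br)c(OC)c(Br)c1OC)[C@@]1(C)CC[C@H]2C1=C[C@H](C(C)(C)O[Si](CC)(CC)CC)CC[C@H]2C | intermediate
23 | 2,4,6-trimethoxy-5-[(1R)-3-methyl-1-[(1R,4R,7R,10R)-11-(triethylsilyloxy)guai-5-en-4-yl]butyl]benzene-1,3-dicarbaldehyde | CC(C)C[C@@H](c1c(OC)c(C=O)c(OC)c(C=O)c1OC)[C@@]1(C)CC[C@H]2C1=C[C@H](C(C)(C)O[Si](CC)(CC)CC)CC[C@H]2C | intermediate
24 | 5-[(1R)-1-[(1R,4R,7R,10R)-11-hydroxyguai-5-en-4-yl]-3-methylbutyl]-2,4,6-trimethoxybenzene-1,3-dicarbaldehyde | CC(C)C[C@@H](c1c(OC)c(C=O)c(OC)c(C=O)c1OC)[C@@]1(C)CC[C@H]2C1=C[C@H](C(C)(C)O)CC[C@H]2C | intermediate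
25 | (−)-macrocarpal D | CC(C)C[C@@H](c1c(O)c(C=O)c(O)c(C=O)c1O)[C@@]1(C)CC[C@H]2C1=C[C@H](C(C)(C)O)CC[C@H]2C | target

**Step count and risk**

Total: 19 steps. Longest linear sequence: 18 steps (steps 1–11 and 13–19); step 12 is a one-step side branch.

Steps most likely to fail:

1. Step 13. Cyclopropanation of the hindered Z alkene may be outrun by carbene dimerization, insertion into the allylic C2–H bonds or attack on the wrong alkene face. The crowded all-cis cyclopropane may also epimerize by C6–C8 homolysis instead of reaching the boat geometry. The fallback delivers the carbene intramolecularly and sets out from dienol 13. Acylation with bromoacetyl bromide (pyridine, CH2Cl2, 0 °C) gives the bromoacetate F1, and N,N′-ditosylhydrazine with DBU converts it into the diazoacetate F2. Rh2(5S-MEPY)4 (dirhodium tetrakis[methyl (5S)-2-oxopyrrolidine-5-carboxylate], enantiomer chosen for the required face) then closes the cyclopropane-fused lactone F3 across C6=C7, in which the three substituents are cis by construction. Reduction with i-Bu2AlH gives the lactol F4. Takai–Utimoto ethylidenation (CH3CHI2, CrCl2, THF) gives the (E)-propenyl cis-divinylcyclopropane carbinol F5, which is less crowded than 17 because C8 carries hydrogen and the carbinol is free. Heating in toluene should give the Cope product, cycloheptadienol F6. Diimide (2-nitrobenzenesulfonylhydrazide, Et3N) reduces only the disubstituted C8=C9 bond to give the guai-5-en-11-ol F7. Bromine–lithium exchange with t-BuLi (5 equiv) and DMF then returns to the route at 24, so that steps 14–18 are not needed.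

2. Step 1. The peri methoxy group and the electron-rich enoate may slow the chiral copper complex so much that conversion stays low or an unselective background addition erodes the enantiomeric purity. The fallback moves the stereo-defining event from alkyl transfer to hydride transfer and sets out from 1 and 2. Uncatalysed-ligand cuprate addition (2, CuI, Me3SiCl, THF, −40 °C) gives the racemic lactone F8. Dehydrogenation with DDQ (dioxane, reflux) gives 4-isobutyl-5,7-dimethoxycoumarin F9. Copper hydride asymmetric conjugate reduction (Cu(OAc)2, DTBM-SEGPHOS, MeSiH(OEt)2, t-BuOH) then returns to the route at 3.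

3. Step 16. Esterification of the hindered acid may stall, or the homoallylic C8 radical may close onto C5=C6 and rearrange by vinyl shift before hydrogen transfer. The fallback avoids a free radical and sets out from ester 19. Reduction with i-Bu2AlH at −78 °C gives the C8 aldehyde F10, and stoichiometric RhCl(PPh3)3 (toluene, 110 °C, Tsuji–Wilkinson decarbonylation) removes the formyl group and returns to the route at 22.

**Further compounds**

F1 | step 13 | (3Z)-4-{(5R)-5-[(1R)-1-Ar′-3-methylbutyl]-5-methylcyclopent-1-en-1-yl}-2-methylbut-3-en-2-yl bromoacetate | CC(C)C[C@@H](c1c(OC)c(Br)c(OC)c(Br)c1OC)[C@@]1(C)CCC=C1/C=C\C(C)(C)OC(=O)CBr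
F2 | step 13 | corresponding diazoacetate | CC(C)C[C@@H](c1c(OC)c(Br)c(OC)c(Br)c1OC)[C@@]1(C)CCC=C1/C=C\C(C)(C)OC(=O)C=[N+]=[N-]
F3 | step 13 | 4,4-dimethyl-6-(cyclopentenyl)-3-oxabicyclo[3.1.0]hexan-2-one, cyclopentenyl cis to the lactone ring | CC(C)C[C@@H](c1c(OC)c(Br)c(OC)c(Br)c1OC)[C@@]1(C)CCC=C1[C@@H]2[C@@H]3C(C)(C)OC(=O)[C@H]23
F4 | step 13 | corresponding lactol (3-oxabicyclo[3.1.0]hexan-2-ol) | CC(C)C[C@@H](c1c(OC)c(Br)c(OC)c(Br)c1OC)[C@@]1(C)CCC=C1[C@@H]2[C@@H]3C(C)(C)OC(O)[C@H]23
F5 | step 13 | 2-{all-cis-2-(cyclopentenyl)-3-[(E)-prop-1-enyl]cyclopropyl}propan-2-ol | CC(C)C[C@@H](c1c(OC)c(Br)c(OC)c(Br)c1OC)[C@@]1(C)CCC=C1[C@@H]2[C@H](C(C)(C)O)[C@@H]2/C=C/C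
F6 | step 13 | (1R,4R,7R,10R)-4-[(1R)-1-Ar′-3-methylbutyl]guaia-5,8-dien-11-ol | CC(C)C[C@@H](c1c(OC)c(Br)c(OC)c(Br)c1OC)[C@@]1(C)CC[C@H]2C1=C[C@H](C(C)(C)O)C=C[C@H]2C
F7 | step 13 | (1R,4R,7R,10R)-4-[(1R)-1-Ar′-3-methylbutyl]guai-5-en-11-ol | CC(C)C[C@@H](c1c(OC)c(Br)c(OC)c(Br)c1OC)[C@@]1(C)CC[C@H]2C1=C[C@H](C(C)(C)O)CC[C@H]2C
F8 | step 1 | racemic 5,7-dimethoxy-4-(2-methylpropyl)chroman-2-one | CC(C)CC1CC(=O)Oc2cc(OC)cc(OC)c21
F9 | step 1 | 4-isobutyl-5,7-dimethoxycoumarin | CC(C)Cc1cc(=O)oc2cc(OC)cc(OC)c12
F10 | step 16 | (1R,4R,7S,8RS,10R)-4-[(1R)-1-Ar′-3-methylbutyl]-11-(triethylsilyloxy)guai-5-ene-8-carbaldehyde | CC(C)C[C@@H](c1c(OC)c(Br)c(OC)c(Br)c1OC)[C@@]1(C)CC[C@H]2C1=C[C@H](C(C)(C)O[Si](CC)(CC)CC)C(C=O)C[C@H]2C
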